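**Strategy.** Everything rests on disconnecting the C9–C10 bond of ring B. Quaternary C10, flanked by the C5 methine at the cis A/B fusion, is recognised as the methyl-bearing alkene carbon of an intact (R)-α-ionone ring (ring A), whose C5 side chain already holds C6–C8. An intramolecular Heck reaction of an α-iodoenone (iodine on C9, ketone at C8, C9=C11 alkene carrying a protected C12 hydroxyl) closes ring B in the 6-exo mode, creates C10 with its methyl group cis to C5–H, and leaves a C8 ketone and an exocyclic enone from which C8 and C9 are set. The C13–C22 triene is joined last by sp3–sp2 Suzuki coupling.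

Key step: step 5

**Remarks**
- Numbering (labdane type): ring A = C1–C5, C10 (C4 = CMe2); ring B = C5–C10; C8 = C(CH3)OH; C9 carries the chain C11–C22. β is the face of the C10 methyl group.
- Target 26 is (1R,2R,4aR,8aS), i.e. 5R,8R,9R,10S: cis-fused, with C5–H, C10–CH3, C8–CH3 and the C9 chain β, and C8–OH and C9–H α. The (R) centre of α-ionone becomes C5 unchanged.
- Assumption: (R)-α-ionone is bought in high enantiomeric purity.
- Protecting-group design: C12–O is carried as a benzyl ether, not a silyl ether. C8–OH must be silylated before C12 is activated, because a free 8-hydroxy-12-iodide would close to the 8,12-tetrahydrofuran. Benzyl can then be removed without touching that silyl ether.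

**Route**

Step 1
Reactants: 1 (R)-α-ionone
Product: 3 (R)-dihydro-α-ionone, via triethylsilyl enol ether 2 (not isolated)
Conditions: Et3SiH, RhCl(PPh3)3 (cat.), neat, 50 °C; then K2CO3, MeOH–H2O, rt
Reagents that add atoms: none
Why: Rhodium-catalysed 1,4-hydrosilylation of the enone (Ojima conjugate reduction) and hydrolysis of the silyl enol ether should reduce only the conjugated alkene under neutral conditions, so the ring alkene stays in place and the C5 stereocentre is untouched.

Step 2
Reactants: 3 (R)-dihydro-α-ionone; 4 (benzyloxy)acetaldehyde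
Product: 6 β-hydroxy ketone (aldol adduct; both carbinol epimers), via lithium enolate 5 (not isolated)
Conditions: LDA, THF, −78 °C; then 4, −78 °C
Reagents that add atoms: none
Why: Kinetic deprotonation of the methyl ketone occurs at the methyl group and the lithium enolate adds to the aldehyde (directed aldol addition); the new carbinol centre is removed in step 3, so its configuration is irrelevant.

Step 3
Reactants: 6 β-hydroxy ketone
Product: 8 (E)-enone, via mesylate 7 (not isolated)
Conditions: MsCl, Et3N, CH2Cl2, 0 °C → rt
Reagents that add atoms: none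
Why: Mesylation followed by E1cB elimination of the β-mesyloxy ketone should give the conjugated enone in its more stable (E) geometry.

Step 4
Reactants: 8 (E)-enone
Product: 9 (Z)-α-iodoenone (Heck precursor)
Conditions: I2, DMAP (cat.), pyridine–CH2Cl2, rt, dark
Reagents that add atoms: iodine, II
Why: Johnson-type α-iodination of an enone (conjugate addition of the pyridine base, iodination of the enolate, E1cB loss of the base) should put iodine on C9 and give the (Z)-isomer with the acyl group and CH2OBn trans, while the isolated ring alkene does not add iodine under anhydrous basic conditions.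

Step 5
Reactants: 9 (Z)-α-iodoenone
Product: 10 cis-fused bicyclic enone (C8 ketone; exocyclic C9=C11 alkene; C1=C2 alkene)
Conditions: Pd(OAc)2 (10 mol %), PPh3 (30 mol %), Ag2CO3, MeCN, 80 °C
Reagents that add atoms: none
Why: Pd(0) adds oxidatively to the C9–I bond with retention of alkene geometry, silver removes iodide, and the cationic alkenylpalladium(II) inserts syn into the C10=C1 ring alkene with C9 bonding to the more substituted C10 and palladium ending on C1; since C10 then has no hydrogen, syn β-hydride elimination can only use a C2 hydrogen, which gives the C1=C2 alkene, and carbonate returns Pd–H to Pd(0). The closest known reaction type is the intramolecular Heck cyclization of alkenyl halides onto trisubstituted cycloalkenes that builds quaternary carbons in cis-fused bicycles. Ring B closes in the 6-exo-trig mode. The new C10 stereocentre is controlled by C5: the three-atom tether C6–C7–C8 can deliver C9 only to the alkene face cis to C6, so the fusion is cis (10S, CH3 syn to C5–H). The step needs 6-exo over 7-endo regioselectivity, which the tether length and the usual exo preference of alkenylpalladium insertions should secure; the (Z)-iodide geometry is carried into the exocyclic alkene, whose geometry has no consequence later.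

Step 6
Reactants: 10 cis-fused bicyclic enone
Product: 11 tertiary allylic alcohol (8α-OH; 8β-CH3)
Conditions: MeLi, CeCl3, THF, −78 °C
Reagents that add atoms: methyllithium, [Li]C
Why: Organocerium 1,2-addition (Imamoto conditions) suppresses enolisation and conjugate addition, and the reagent should approach C8 from the convex β face of the cis-fused bicycle (the face of C5–H and C10–CH3, away from ring A folded under the α face), so CH3 ends up β and OH α (8R).

Step 7
Reactants: 11 tertiary allylic alcohol
Product: 12 saturated tertiary alcohol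
Conditions: H2 (1 atm), [Ir(cod)(PCy3)(py)]PF6 (cat.), CH2Cl2, 0 °C → rt
Reagents that add atoms: none
Why: Hydroxyl-directed hydrogenation with Crabtree's catalyst: iridium bound to the 8α-OH delivers hydrogen to the α face of the exocyclic C9=C11 alkene, so C9–H is cis to OH and the side chain is β (9R), and the C1=C2 alkene is saturated in the same operation without stereochemical consequence.

Step 8
Reactants: 12 saturated tertiary alcohol
Product: 13 triethylsilyl ether
Conditions: TESOTf, 2,6-lutidine, CH2Cl2, −78 → 0 °C
Reagents that add atoms: triethylsilyl trifluoromethanesulfonate, CC[Si](CC)(CC)OS(=O)(=O)C(F)(F)F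
Why: Silylation of the tertiary alcohol with a silyl triflate masks C8–OH, which would otherwise attack activated C12 and close a tetrahydrofuran in the following steps.

Step 9
Reactants: 13 triethylsilyl ether
Product: 14 primary alcohol
Conditions: H2 (1 atm), Pd(OH)2/C, EtOAc, rt
Reagents that add atoms: none
Why: Palladium-catalysed hydrogenolysis of the benzyl ether should free C12–OH in a molecule that no longer contains an alkene, the tertiary silyl ether being stable in neutral ethyl acetate.

Step 10
Reactants: 14 primary alcohol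
Product: 15 primary iodide
Conditions: I2, PPh3, imidazole, CH2Cl2, 0 °C → rt
Reagents that add atoms: iodine, II
Why: Appel-type iodination converts the unhindered primary alcohol into the iodide by SN2 displacement of the alkoxyphosphonium ion, with C8–O safely silylated.

Step 11
Reactants: 16 1-(trimethylsilyl)propyne; 17 geranyl bromide
Product: 19 silylated dienyne, via 3-lithio-1-(trimethylsilyl)propyne 18 (not isolated)
Conditions: n-BuLi, THF, −78 °C; then 17, −78 °C → rt
Reagents that add atoms: none
Why: The lithiated silylpropyne reacts as a propargyl anion and displaces the primary allylic bromide in an SN2 alkylation that leaves the (E)-alkene of the geranyl unit unchanged.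

Step 12
Reactants: 19 silylated dienyne
Product: 20 terminal alkyne
Conditions: K2CO3, MeOH, rt
Reagents that add atoms: none
Why: Base-catalysed methanolysis cleaves the alkynyl C–Si bond (protodesilylation) without affecting the alkenes.

Step 13
Reactants: 20 terminal alkyne
Product: 22 (E)-vinyl iodide, via alkenyldimethylalane 21 (not isolated)
Conditions: AlMe3, Cp2ZrCl2 (cat.), CH2Cl2, 0 °C → rt; then I2, THF, −30 → 0 °C
Reagents that add atoms: trimethylaluminium, C[Al](C)C; iodine, II
Why: Negishi zirconium-catalysed carboalumination adds CH3 and aluminium syn across the terminal alkyne with aluminium on the terminal carbon, and iodinolysis with retention gives the (E)-trisubstituted vinyl iodide.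

Step 14
Reactants: 15 primary iodide; 22 (E)-vinyl iodide
Product: 25 triethylsilyl ether of the target, via alkyllithium 23 (not isolated), via lithium alkyl(methoxy)borate 24 (not isolated)
Conditions: t-BuLi, Et2O, −78 °C; B-MeO-9-BBN, THF, −78 °C → rt; then 22, PdCl2(dppf) (cat.), AsPh3, aq. K3PO4, DMF, rt
Reagents that add atoms: none
Why: B-alkyl Suzuki–Miyaura coupling: iodine–lithium exchange and trapping with B-methoxy-9-BBN give a borate that transfers its primary alkyl group to palladium, and reductive elimination with the alkenyl iodide forms C12–C13 with retention of the (E) geometry.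

Step 15
Reactants: 25 triethylsilyl ether of the target
Product: 26 target
Conditions: TBAF, THF, rt → 40 °C
Reagents that add atoms: none
Why: Fluoride-mediated cleavage of the tertiary triethylsilyl ether frees C8–OH under non-acidic conditions that leave the triene untouched.

**Compound list**

1 | (R)-α-ionone, (3E)-4-[(1R)-2,6,6-trimethylcyclohex-2-en-1-yl]but-3-en-2-one | CC(=O)/C=C/[C@H]1C(C)=CCCC1(C)C | starting material
2 | triethylsilyl enol ether of 3, triethyl({4-[(1R)-2,6,6-trimethylcyclohex-2-en-1-yl]but-2-en-2-yl}oxy)silane (E/Z mixture) | CC1=CCCC(C)(C)[C@H]1CC=C(C)O[Si](CC)(CC)CC | intermediate (not isolated)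
3 | (R)-dihydro-α-ionone, 4-[(1R)-2,6,6-trimethylcyclohex-2-en-1-yl]butan-2-one | CC1=CCCC(C)(C)[C@H]1CCC(C)=O | intermediate
4 | (benzyloxy)acetaldehyde | O=CCOCc1ccccc1 | starting material
5 | kinetic lithium enolate of 3, lithium 4-[(1R)-2,6,6-trimethylcyclohex-2-en-1-yl]but-1-en-2-olate | CC1=CCCC(C)(C)[C@H]1CCC(=C)O[Li] | intermediate (not isolated)
6 | 1-(benzyloxy)-2-hydroxy-6-[(1R)-2,6,6-trimethylcyclohex-2-en-1-yl]hexan-4-one (both C2 epimers) | CC1=CCCC(C)(C)[C@H]1CCC(=O)CC(O)COCc1ccccc1 | intermediate
7 | methanesulfonate of 6 (at the C2 hydroxyl) | CC1=CCCC(C)(C)[C@H]1CCC(=O)CC(COCc1ccccc1)OS(C)(=O)=O | intermediate (not isolated)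
8 | (2E)-1-(benzyloxy)-6-[(1R)-2,6,6-trimethylcyclohex-2-en-1-yl]hex-2-en-4-one | CC1=CCCC(C)(C)[C@H]1CCC(=O)/C=C/COCc1ccccc1 | intermediate
9 | (2Z)-1-(benzyloxy)-3-iodo-6-[(1R)-2,6,6-trimethylcyclohex-2-en-1-yl]hex-2-en-4-one | CC1=CCCC(C)(C)[C@H]1CCC(=O)/C(I)=C/COCc1ccccc1 | intermediate
10 | (1E,4aR,8aS)-1-[2-(benzyloxy)ethylidene]-5,5,8a-trimethyl-3,4,4a,5,6,8a-hexahydronaphthalen-2(1H)-one (cis-fused; 5β-H; 10β-CH3) | O=C1CC[C@@H]2C(C)(C)CC=C[C@]2(C)/C1=C\COCc1ccccc1 | intermediate
11 | (1E,2R,4aR,8aS)-1-[2-(benzyloxy)ethylidene]-2,5,5,8a-tetramethyl-1,2,3,4,4a,5,6,8a-octahydronaphthalen-2-ol (8α-OH; 8β-CH3) | c1ccccc1COC\C=C1/[C@@]2(C)C=CCC(C)(C)[C@H]2CC[C@@]1(C)O | intermediate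
12 | (1R,2R,4aR,8aS)-1-[2-(benzyloxy)ethyl]-2,5,5,8a-tetramethyldecahydronaphthalen-2-ol | c1ccccc1COCC[C@@H]1[C@@]2(C)CCCC(C)(C)[C@H]2CC[C@@]1(C)O | intermediate
13 | {[(1R,2R,4aR,8aS)-1-[2-(benzyloxy)ethyl]-2,5,5,8a-tetramethyldecahydronaphthalen-2-yl]oxy}triethylsilane | c1ccccc1COCC[C@@H]1[C@@]2(C)CCCC(C)(C)[C@H]2CC[C@@]1(C)O[Si](CC)(CC)CC | intermediate
14 | 2-{(1R,2R,4aR,8aS)-2,5,5,8a-tetramethyl-2-[(triethylsilyl)oxy]decahydronaphthalen-1-yl}ethan-1-ol | OCC[C@@H]1[C@@]2(C)CCCC(C)(C)[C@H]2CC[C@@]1(C)O[Si](CC)(CC)CC | intermediate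
15 | {[(1R,2R,4aR,8aS)-1-(2-iodoethyl)-2,5,5,8a-tetramethyldecahydronaphthalen-2-yl]oxy}triethylsilane | ICC[C@@H]1[C@@]2(C)CCCC(C)(C)[C@H]2CC[C@@]1(C)O[Si](CC)(CC)CC | intermediate
16 | 1-(trimethylsilyl)propyne | CC#C[Si](C)(C)C | starting material
17 | geranyl bromide, (2E)-1-bromo-3,7-dimethylocta-2,6-diene | CC(C)=CCC/C(C)=C/CBr | starting material
18 | 3-lithio-1-(trimethylsilyl)propyne | [Li]CC#C[Si](C)(C)C | intermediate (not isolated)
19 | [(5E)-6,10-dimethylundeca-5,9-dien-1-yn-1-yl]trimethylsilane | CC(C)=CCC/C(C)=C/CCC#C[Si](C)(C)C | intermediate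
20 | (5E)-6,10-dimethylundeca-5,9-dien-1-yne | CC(C)=CCC/C(C)=C/CCC#C | intermediate
21 | dimethyl[(1E,5E)-2,6,10-trimethylundeca-1,5,9-trien-1-yl]alane | CC(C)=CCC/C(C)=C/CC/C(C)=C/[Al](C)C | intermediate (not isolated)
22 | (1E,5E)-1-iodo-2,6,10-trimethylundeca-1,5,9-triene | CC(C)=CCC/C(C)=C/CC/C(C)=C/I | intermediate
23 | alkyllithium from 15 (lithium in place of iodine at C12) | [Li]CC[C@@H]1[C@@]2(C)CCCC(C)(C)[C@H]2CC[C@@]1(C)O[Si](CC)(CC)CC | intermediate (not isolated)
24 | lithium B-methoxy-B-alkyl-9-borabicyclo[3.3.1]nonan-9-uide (alkyl = C12 of 23) | [Li+].CO[B-]1(CC[C@@H]3[C@@]4(C)CCCC(C)(C)[C@H]4CC[C@@]3(C)O[Si](CC)(CC)CC)C2CCCC1CCC2 | intermediate (not isolated)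
25 | triethyl{[(1R,2R,4aR,8aS)-2,5,5,8a-tetramethyl-1-[(3E,7E)-4,8,12-trimethyltrideca-3,7,11-trien-1-yl]decahydronaphthalen-2-yl]oxy}silane | CC(C)=CCC/C(C)=C/CC/C(C)=C/CC[C@@H]1[C@@]2(C)CCCC(C)(C)[C@H]2CC[C@@]1(C)O[Si](CC)(CC)CC | intermediate
26 | (1R,2R,4aR,8aS)-2,5,5,8a-tetramethyl-1-[(3E,7E)-4,8,12-trimethyltrideca-3,7,11-trien-1-yl]decahydronaphthalen-2-ol | CC(C)=CCC/C(C)=C/CC/C(C)=C/CC[C@@H]1[C@@]2(C)CCCC(C)(C)[C@H]2CC[C@@]1(C)O | target

**Step count.** Total: 15 steps. Longest linear sequence: 12 steps (steps 1–10, 14 and 15, from 1).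

**Steps most likely to fail**

1. Step 5 (Heck closure). Migratory insertion of the electron-poor, hindered alkenylpalladium into the trisubstituted ring alkene may be slower than protodeiodination or base-induced decay of the iodoenone. The fallback moves the cyclization to the allylic-alcohol oxidation level, where the palladium partner is an ordinary electron-neutral alkenyl iodide. It sets out from 9. Luche reduction (NaBH4, CeCl3·7H2O, MeOH, −40 °C) should give the iodo allylic alcohol F1 as a mixture of C8 epimers. Heck cyclization of F1 (Pd(OAc)2, PPh3, Ag2CO3, MeCN, 80 °C) should close ring B with the same cis fusion and give the bicyclic allylic alcohol F2. Dess–Martin oxidation of F2 converges both epimers on 10, where the route is rejoined.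

2. Step 6 (methyl addition). Facial selectivity may be poor or reversed if the cis-decalin reacts through the conformer in which C10–CH3 is axial on ring B and shields the β face of C8.

3. Step 7 (directed hydrogenation). The cationic iridium catalyst may deactivate before the congested exocyclic alkene between C8 and C10 is reduced, or acidic iridium hydrides may ionise the tertiary allylic alcohol.

**Further compounds**

F1 | step 5 | (2Z)-1-(benzyloxy)-3-iodo-6-[(1R)-2,6,6-trimethylcyclohex-2-en-1-yl]hex-2-en-4-ol (both C4 epimers) | CC1=CCCC(C)(C)[C@H]1CCC(O)/C(I)=C/COCc1ccccc1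
F2 | step 5 | (1E,4aR,8aS)-1-[2-(benzyloxy)ethylidene]-5,5,8a-trimethyl-1,2,3,4,4a,5,6,8a-octahydronaphthalen-2-ol (both C2 epimers) | OC1CC[C@@H]2C(C)(C)CC=C[C@]2(C)/C1=C\COCc1ccccc1
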